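You read this flask at 0.161 h, when 5.0% of the starting material is gone, and you want to know where the catalyst stands at that moment.

starting material 1.0 M; salt in the second phase 1.00 equiv; spent carrier 3.5 mol%; volume of the second phase over the first 0.50

    fresh carrier ⇌ dormant form (K1 = 1.8, k1 = 11 h⁻¹)
    spent carrier + salt in the second phase ⇌ fresh carrier + spent salt in the second phase (K2 = 0.59, k2 = 19 M⁻¹ h⁻¹)
    starting material + fresh carrier → product + spent carrier (k3 = 25 M⁻¹ h⁻¹)

* the form that holds most of the catalyst when 5.0% of the starting material are converted (dormant form / spent carrier / fresh carrier)
* its share of the catalyst then
* apparent order in salt in the second phase when 5.0% of the starting material are converted (percent change of the rate of making product for one percent more salt in the second phase charged)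

All the catalyst starts as spent carrier, so reckon with what the dormant form still has to gain, not with what it has gained.

1. At the charge, spent carrier regenerates at 38.0 h⁻¹ and fresh carrier turns over at 25.0 h⁻¹. Fresh carrier and dormant form relax together at 17.1 h⁻¹.
2. In a steady round, the dormant form is K1 times the fresh carrier, which gives a steady dormant share of 52.1%.
3. The three forms approach this share at a slow rate of 11.7 h⁻¹ and a fast rate of 68.4 h⁻¹. Once the fast part has died, the gap left, the fraction of the steady share not yet reached, is fast/(fast − slow) times exp(−slow·t). At your reading it is 18.2%.
4. Bound from above: take salt as charged, no back-step, and fresh carrier's loss at its lowest in the window, 23.7 h⁻¹. The gap is then 17.9%, and the dormant share is 43.1%.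
5. Bound from below: give the back-step of the salt exchange, for the whole window, all the spent salt the window can hold, 8.50% of the charge, and take the same amount off the salt. Regeneration falls to 34.8 h⁻¹, and fresh carrier's loss rises to 30.5 h⁻¹. The gap becomes 20.2%, the steady share 49.0%, and the share at your reading is 39.1%.
6. Split the remainder in the steady ratio, and the form that holds most of the catalyst is dormant form.
7. In a steady round, the order in salt equals the spent share. Taking that rule over to your reading, I commit to 0.285.

The forecast gives dormant form at 41% and an order of 0.35, with a share lower than the bound from above and higher than the bound from below, and says “the rate responds only weakly to salt”.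

The simulation gives dormant form at 40.8%, with fresh carrier at 31.9%, spent carrier at 27.3% and an order of 0.37.

In this flask, spent carrier regenerates at 38 h⁻¹ as charged, faster than fresh carrier turns over at 25 h⁻¹, and the dormant share stands 21.7% short of the steady share as charged, against a reckoned gap of 18.2%. For the flask with twice the spent carrier, keep the rates of the bound from below and read at half the time: the gap opens to 48.9%, which puts the factor on the rate at 2.46, and that flask shows 2.37.

The constants used here belong to no real substance; the rest is arithmetic.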